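Decide first which constant goes to 4.0 h, because the readings stop at 2.50 h and the question lies beyond them.

| flask | starting material | remark | time |
|---|---|---|---|
| epsilon | 0.25 M | run made earlier |  |
| beta | 1 M | run made earlier |  |
| flask | 0.50 M |  | 4.0 h |

| run | time / h | target / % | starting material / % | isomer of the product B / % |
|---|---|---|---|---|
| epsilon | 0.333 | 19 | 70 | 0 |
| epsilon | 0.833 | 28 | 41 | 4 |
| epsilon | 1.50 | 36 | 27 | 5 |
| epsilon | 2.50 | 36 | 13 | 9 |
| beta | 0.667 | 30 | 52 | 4 |
| beta | 1.33 | 35 | 29 | 9 |
| beta | 2.00 | 37 | 15 | 8 |
| beta | 2.50 | 39 | 10 | 11 |

(scatter of a reading: 2 percentage points)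

1. concentration of target at 4.0 h, in M
2. concentration of starting material at 4.0 h, in M
3. concentration of isomer of the product B at 4.0 h, in M



Our yardstick is the running mean constant k̄, an apparent first-order constant: the logarithm of charge over remaining starting material, divided by the time elapsed. It replaces the curve up to that time by one mean slope. At the last readings k̄ is 0.816 h⁻¹ in the epsilon run and 0.921 h⁻¹ in the beta run, with a mean of 0.869 h⁻¹.

One of us holds that k̄ is a single constant: the last readings of the two runs stand 3 percentage points apart, with a scatter of 2 points on each, so c(starting material) at 4.0 h is 0.0155 M. The other holds that k̄ slides, since the early readings give 1.07 h⁻¹ in the epsilon run and 0.980 h⁻¹ in the beta run, with a mean of 1.03 h⁻¹, higher than the late mean. A straight line through these two means reaches 0.734 h⁻¹ at 4.0 h, lower than the late mean. I commit to this second view, which gives c(starting material) = 0.0265 M.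

The forecast, reasoning that “Starting material decays first order”, differs from my figure and gives c(starting material) = 0.0125 M, c(target) = 0.175 M and c(isomer of the product B) = 0.085 M.

The flask gives c(starting material) = 0.0380 M, c(target) = 0.166 M and c(isomer of the product B) = 0.0735 M.

    starting material ⇌ isomer of the product A (K = 180, k = 0.00567 min⁻¹)
    target ⇌ isomer of the product B (K = 0.590, k = 0.00339 min⁻¹)
    starting material ⇌ target (K = 3.90, k = 0.0103 min⁻¹)
    starting material ⇌ third isomer (K = 0.680, k = 0.00167 min⁻¹)

In this flask k̄ is 0.883 h⁻¹ at 2.00 h, the region where a single constant near the late mean 0.869 h⁻¹ serves, but 0.644 h⁻¹ at 4.0 h, lower than that mean and lower than my 0.734 h⁻¹, so k̄ does slide, and further than my line reached. Starting material and target exchange with a relaxation half-life of 0.893 h by this step alone, short against 4.0 h. Carried to the neighbour charged with 0.30 M and read at the same time, the k̄ of this flask at 4.0 h gives 0.0228 M, and that neighbour holds 0.0228 M of starting material.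

The numbers in the tables stem from a simulated flask with constants of no real substance, and the scatter is random.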